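**Numbering used throughout.** Ring A: C1 (methyl), C2 (H), C3 (OH), C4 (CHO), C5 (ether O), C6 (bears the ester carbonyl C7). Ring B: C1′ (ester O), C2′ (CH2O–fumarate), C3′ (OH), C4′ (lactone C=O), C5′ (lactol carbon), C6′ (ether O). Ring C is the seven-membered ring O–C5–C6–C7(=O)–O–C1′–C6′.

## The problem

The target 24 is a depsidone: ring A and the fully substituted ring B are joined twice, by the ester C7(=O)–O–C1′ and by the diaryl ether C5–O–C6′, and these two links make the seven-membered ring C. Ring B carries in sequence an ester oxygen, a benzylic CH2O acylated by fumaric acid, a phenol and a fused 3-hydroxyphthalide (lactone carbonyl on C4′, lactol carbon on C5′), so its pattern cannot be left to the weak regiocontrol of electrophilic substitution. The only stereocenter is the (R) lactol carbon, a hemiacetal of an ortho-formyl benzoic acid that epimerizes by ring opening; no other stereocenter exists to control it, so it can only be fixed last and outside solution equilibria. The E double bond comes with the fumarate. The molecule is fragile: the C2′ benzylic ester next to the C3′ phenol ionizes to an ortho-quinone methide with base, heat or nucleophilic solvents, and the aryl ester is cleaved or rearranged by phenoxides. The fumarate adds amines and thiols and is lost on hydrogenation, and both the C4 aldehyde and the lactol can be oxidized or reduced. Protecting groups must therefore leave under neutral conditions, and no base may be used once the free C3′ phenol and the fumarate coexist. A late closure of ring C is possible because, in the open depside, C6′ is the single unsubstituted carbon of ring B, lies para to the free C3′ hydroxyl and ortho to the C1′ ester oxygen, and is held under the C5 hydroxyl by the C7 ester: the geometry of an oxidative phenol coupling.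

## Retrosynthesis

**Lactol configuration (24 ⇒ 23 ⇒ 22).** No skeletal bond is cut. Target 24 is taken back to its crystalline ammonium salt 23 and then to depsidone 22, whose lactol carbon is an equilibrating pair. Because the hemiacetal opens and recloses, an earlier asymmetric step would be erased and a classical resolution would waste half the material. A crystallization that feeds on the equilibrium can in principle convert all of 22. The fumaric carboxylic acid is the handle for the salt. The base must be tertiary, so that it neither condenses with the aldehyde or the lactol nor adds to the fumarate. The forward operation needs a lattice that accepts one lactol configuration and a salt break that never dissolves the product.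

**Ring C (22 ⇒ 21).** The bond cut is the ether bond between the C5 oxygen and C6′. This opens ring C and leaves depside 21 with a C5 hydroxyl and a C6′ hydrogen; 21 is drawn without lactol configuration because that carbon equilibrates.
- The neighbouring cut at the ester C7–O would need a diaryl ether synthesis between two partners substituted on both flanks, followed by lactonization onto the most hindered phenol.
- A redox-neutral version of the same ether cut would need an extra oxygen or halogen on a ring B that already has five substituents.
- The oxidative cut needs neither: the precursor has one substituent fewer and is assembled by one acylation, and nothing has to be deprotected after the closure.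

The forward reaction must be a two-electron oxidation that touches only the two phenols in the presence of an aldehyde, a lactol, a benzylic ester and an electron-poor alkene. Both rings are electron-poor, so no chemical one-electron oxidant is selective enough. The closure is therefore entrusted to a depsidone-forming cytochrome P450, which performs exactly this depside-to-depsidone change at neutral pH in the producing organisms. To strengthen this, 21 is offered fully deprotected, so that at pH 7.4 its lactol opens to a free C4′ carboxylate like that of the native depsides. The route is also laid out so that a halogenated depside for a copper-mediated closure is reachable from the same intermediates.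

**Unmasking (21 ⇒ 20 ⇒ 19).** Four allyl–oxygen bonds are reinstated: the two phenol ethers on ring A, the ester on the C4′ carboxyl and the outer fumarate ester. The lactol is carried as a C5′ aldehyde plus C4′ allyl ester, because a free lactol hydroxyl would be acylated in the coupling. When the acid is freed, formyl acid 20 closes to 21 by itself. Allyl is chosen because it leaves by palladium-catalysed allyl transfer under neutral conditions. Acid-labile sets would need strong acid on a benzylic ester beside a free phenol, hydrogenolysis would reduce the fumarate, and base is excluded. Protected depside 19 has no free carboxylic acid, no lactol and only one free phenol, and is stable to chromatography.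

**Ester link (19 ⇒ 4 + 17).** The bond cut is C7–O(C1′), giving ring A acid 4 and ring B phenol 17. In 17 the C3′ hydroxyl is hydrogen-bonded to the C4′ ester, so only the C1′ hydroxyl should be acylated and ring B needs no phenol protection. The fumarate is already in place. Attaching it after the coupling would require a free benzylic alcohol beside the aryl ester, which invites acyl migration. The forward reaction must acylate a hindered, electron-poor phenol with a di-ortho-substituted acid without generating a phenoxide; activation as mixed anhydride 18 in an acidic medium does this.

**Fumarate and phenol release (17 ⇒ 16 ⇒ 15 + 7).** The two MOM ethers and the dimethyl acetal of 16 are reinstated, then the benzylic ester is cut to alcohol 15 and half-ester 7. The ester is made while both flanking phenols are capped, so no quinone methide can form and 15 has a single hydroxyl. The acid step then has to spare the benzylic ester, which the electron-poor ring should allow.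

**Ring B carbons (15 ⇒ 12 ⇒ 10 ⇒ 9 ⇒ 8).** The C4′ carboxyl carbon and then the C2′ hydroxymethyl carbon are removed, leading to acetal 10 and through aldehyde 9 to 3,5-dihydroxybenzaldehyde 8. The C5′ carbon is present from the start at the aldehyde oxidation level, so no benzylic oxidation is needed. Compound 10 has a mirror plane. The first lithiation can only go between the two MOM ethers (C2′), and in 12 the two remaining positions are equivalent (C4′), so regiochemistry is fixed by symmetry. Electrophilic formylation of a resorcinol ester would instead give mixtures at C2′ and C6′. The C6′ hydrogen is what remains.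

**Ring A (4 ⇒ 3 ⇒ 2 ⇒ 1).** The carboxylic acid is taken back to methyl ester 3, the allyl ethers to methyl haematommate 2, and the formyl group is removed to give methyl orsellinate 1. The formyl group is introduced first, between two free hydroxyls, where chelation directs it. The phenols are capped before saponification, because a phenoxide would deactivate the hindered ester.

**Half-ester (7 ⇒ 6 ⇒ 5).** Half-ester 7 comes from maleic anhydride 5 through Z half-ester 6. The E geometry is thermodynamic.

## Roads not taken

**Alternative 1:** ring B from a four-membered ring.
- Cut: inside ring B. The benzene ring is taken back to cyclobutenone A2, made by two carbanion additions to diisopropyl squarate A1, so that C3′–C4′ is the last bond formed.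
- Forward key step: on heating, A2 undergoes four-electron ring opening and six-electron ring closure, the former carbonyl carbon (future C3′) bonding to the acrylate carbon (future C4′). Enolization gives hydroquinone A3 with the C1′ isopropyl ether, a MOM-protected C2′ hydroxymethyl, the C4′ tert-butyl ester, the C5′ diethyl acetal and free hydroxyls on C3′ and C6′.
- Merits: every substituent is placed by the order of additions, not by aromatic substitution. In one respect this road is better than the chosen one: A3 already has an oxygen on C6′, so ring C could be closed by established ether and ester chemistry without an enzymatic step that lacks precedent on this substrate.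
- Weak points: it solves ring B only. Ring C still needs an ether from the hindered C6′ hydroxyl to a halogenated ring A and a lactonization onto C1′ after the isopropyl group is removed with a strong Lewis acid. The two hydroquinone hydroxyls must be told apart. The second carbanion is a metallated acrylate bearing an acetal, which is hard to generate. Four different protecting groups come off under acids of increasing strength before the fumarate can be attached.
- Comparison: the chosen plan sets against the precedented ring closure a ring B phenol 17 reached in six steps with regiochemistry fixed by symmetry, no extra oxygen or halogen on ring B, and one neutral deprotection. The iodide fallback recovers much of what this road offers if the enzyme fails.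

**Alternative 2:** ring A and ring C by photochemical benzannulation.
- Cut: all of ring A (bonds C6–C1, C3–C4, C6–C5, C3–C2) and with it ring C. The precursor is diazo keto ester A4, in which the future C6 is a diazo carbon between a methacryloyl group and the aryl ester of ring B, and the C6′ oxygen carries an alkynyl ether.
- Forward key step: light removes the diazo nitrogen with 1,2-shift of the isopropenyl group (Wolff rearrangement, bond C6–C1). The cumulated C=C=O unit adds across the tethered alkynyl ether (bonds C3–C4 and C6–C5), and the four-membered ring opens and recloses (bond C3–C2) to phenol A5, a protected depsidone with the C4 formyl group as its dimethyl acetal.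
- Merits: three carbon–carbon bonds and two rings in one operation. Every ring A substituent is set by the connectivity of A4, with no formylation regiochemistry and no esterification of a di-ortho-substituted acid. The ether oxygen is in place, so no phenol is oxidized. In convergence and in avoiding the oxidation it is superior to the chosen plan.
- Weak points: A4 needs a ring B with an additional oxygen on C6′ converted into an aryl alkynyl ether next to the acylated C1′ oxygen, which is harder than 17 by one substituent and several steps. The intramolecular cycloaddition must build a strained bicycle containing the seven-membered ring, against dimerization and photo-Fries cleavage of the aryl ester; in this ring size it is no better precedented than the enzymatic closure. A5 still carries a silyl ether, a MOM ether, a tert-butyl ester and two acetals, so the end game is several acidic operations and a late acylation of the benzylic alcohol beside a free phenol.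
- Comparison: the chosen plan sets against the cascade a shorter route from a commercial ring A and an end game without acid or base.

**Alternative 3:** ring A grown on the ring B phenol.
- Cut: the ester bond C7–O(C1′) and, inside ring A, the bond C6–C1.
- Forward key step: heating diketo-dioxinone A6 with fluorophenol A7 triggers cycloreversion of the dioxinone ring. The C1′ hydroxyl of A7 adds to the C=C=O unit set free (bond C7–O), and the chain closes ring A by aldol condensation of C6 onto the C1 ketone and dehydration. The product is depside A8, the orsellinate of ring B with fluorine on C6′.
- Merits: the ester to the hindered phenol forms by ketene capture under neutral thermal conditions, at least as good as step 11. The C6′ fluorine prepares a closure by nucleophilic aromatic substitution, a reaction type with ample precedent, which the enzymatic closure cannot claim.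
- Weak points: A8 lacks the C4 formyl group, which would have to be introduced late between two hydroxyls of a depside, with C2 competing. The fluoride is activated only by the C5′ carbonyl once the acetal is removed. The closure then needs a phenoxide and heat on a depside whose C1′ is para to the C4′ ester, the setting for Smiles rearrangement or ester cleavage. The fluorinated ring B needs its own synthesis. Silyl, MOM, tert-butyl and acetal groups must again be removed with acid before the fumarate goes on beside a free phenol.
- Comparison: the chosen plan sets against the better-precedented closure a formyl group carried from step 1, a coupling and closure free of base, and fewer steps.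

Key step: step 13

Remark on the chemistry: the lactol carbon epimerizes in solution by ring opening to the 2-formylbenzoic acid, so 21 and 22 are drawn without configuration, the (R) descriptor of 24 is taken to apply to the isolated crystalline solid, and the amine of step 14 is whichever enantiomer screening shows to crystallize with the (R)-lactol.

## Route

Step 1
Reactants: 1 methyl orsellinate (methyl 2,4-dihydroxy-6-methylbenzoate)
Product: 2 methyl haematommate (methyl 3-formyl-2,4-dihydroxy-6-methylbenzoate)
Conditions: Cl2CHOMe, TiCl4, CH2Cl2, −78 → 0 °C; aq HCl
Reagents that add atoms: dichloromethyl methyl ether, COC(Cl)Cl; water, O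
Why: Rieche formylation (TiCl4-promoted Friedel–Crafts reaction of a dichloromethyl ether); the carbon between the two hydroxyls is ortho to both and is reached through the titanium phenoxide chelate, so it should be the main site, and the isomer formylated next to the methyl group should be removable by crystallization.

Step 2
Reactants: 2 methyl haematommate
Product: 3 methyl 2,4-bis(allyloxy)-3-formyl-6-methylbenzoate
Conditions: allyl bromide, K2CO3, DMF, 60 °C
Reagents that add atoms: allyl bromide, C=CCBr
Why: Williamson etherification; carbonate in warm DMF alkylates both hydrogen-bonded hydroxyls, which removes the phenoxide that would deactivate the ester in step 3 and leaves ring A without a nucleophile in step 11.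

Step 3
Reactants: 3 methyl 2,4-bis(allyloxy)-3-formyl-6-methylbenzoate
Product: 4 2,4-bis(allyloxy)-3-formyl-6-methylbenzoic acid
Conditions: KOH, MeOH–H2O, 70 °C; then aq HCl, 0 °C
Reagents that add atoms: potassium hydroxide, [K+].[OH-]
Why: Saponification (acyl–oxygen cleavage) of a di-ortho-substituted benzoate; with the phenols capped the ring is neutral, so hydroxide should reach the ester on prolonged heating, and the aldehyde flanked by two ether groups is too hindered for a Cannizzaro reaction at this concentration.

Step 4
Reactants: 5 maleic anhydride
Product: 7 mono-allyl fumarate ((2E)-4-(allyloxy)-4-oxobut-2-enoic acid), via mono-allyl maleate 6 (not isolated)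
Conditions: allyl alcohol, 60 °C; then AcCl (5 mol %), toluene, 85 °C
Reagents that add atoms: allyl alcohol, C=CCO
Why: Ring opening of a cyclic anhydride by an alcohol gives the Z half-ester, and reversible addition of HCl (from catalytic AcCl) to the double bond isomerizes it to the thermodynamically favoured, crystalline E half-ester, the reaction type used for other monoalkyl fumarates.

Step 5
Reactants: 8 3,5-dihydroxybenzaldehyde
Product: 9 3,5-bis(methoxymethoxy)benzaldehyde
Conditions: MOMCl, i-Pr2NEt, CH2Cl2, 0 → 20 °C
Reagents that add atoms: chloromethyl methyl ether, COCCl
Why: Alkylation of phenols with a chloromethyl ether (MOM protection); MOM is chosen because it directs both later lithiations and leaves with mild acid.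

Step 6
Reactants: 9 3,5-bis(methoxymethoxy)benzaldehyde
Product: 10 1-(dimethoxymethyl)-3,5-bis(methoxymethoxy)benzene
Conditions: HC(OMe)3, MeOH, PPTS (cat.), 40 °C; Et3N quench
Reagents that add atoms: trimethyl orthoformate, COC(OC)OC; methanol, CO
Why: Acid-catalysed acetalization driven by the orthoformate as water scavenger; the acetal hides the aldehyde from organolithiums and serves as the second directing group in step 8.

Step 7
Reactants: 10 1-(dimethoxymethyl)-3,5-bis(methoxymethoxy)benzene
Product: 12 [4-(dimethoxymethyl)-2,6-bis(methoxymethoxy)phenyl]methanol, via aryllithium 11 (not isolated)
Conditions: n-BuLi, THF, 0 °C; (CH2O)n, 0 → 20 °C; then H2O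
Reagents that add atoms: formaldehyde (from paraformaldehyde), C=O
Why: Directed ortho-metalation followed by hydroxymethylation with formaldehyde; the hydrogen between the two MOM ethers is the most acidic because lithium is held by both oxygens, and the mirror symmetry of 10 makes this site unique.

Step 8
Reactants: 12 [4-(dimethoxymethyl)-2,6-bis(methoxymethoxy)phenyl]methanol
Product: 15 allyl 6-(dimethoxymethyl)-3-(hydroxymethyl)-2,4-bis(methoxymethoxy)benzoate, via dilithio species 13 (not isolated), via lithium carboxylate 14 (not isolated)
Conditions: n-BuLi (2.3 equiv), TMEDA, THF, −40 → 0 °C; CO2, −78 → 0 °C; H2O; then allyl bromide, Bu4NBr (cat.), CH2Cl2–H2O, 20 °C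
Reagents that add atoms: carbon dioxide, O=C=O; allyl bromide, C=CCBr
Why: Directed ortho-metalation of the lithium alkoxide, carboxylation and phase-transfer O-alkylation of the carboxylate; the two remaining ring positions are equivalent and each lies between a MOM ether and the acetal, the alkoxide shields the benzylic hydrogens from the base, and a carboxylate is allylated far faster than a neutral alcohol. The acid is never liberated, so it cannot close onto the neighbouring acetal.

Step 9
Reactants: 15 allyl 6-(dimethoxymethyl)-3-(hydroxymethyl)-2,4-bis(methoxymethoxy)benzoate; 7 mono-allyl fumarate
Product: 16 allyl 3-({[(2E)-4-(allyloxy)-4-oxobut-2-enoyl]oxy}methyl)-6-(dimethoxymethyl)-2,4-bis(methoxymethoxy)benzoate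
Conditions: EDC·HCl, DMAP (cat.), CH2Cl2, 0 → 20 °C
Reagents that add atoms: none
Why: Steglich (carbodiimide/DMAP) esterification of the only hydroxyl in 15; both flanking phenols are still capped, so no ortho-quinone methide can form while the benzylic ester is made.

Step 10
Reactants: 16 allyl 3-({[(2E)-4-(allyloxy)-4-oxobut-2-enoyl]oxy}methyl)-6-(dimethoxymethyl)-2,4-bis(methoxymethoxy)benzoate
Product: 17 allyl 3-({[(2E)-4-(allyloxy)-4-oxobut-2-enoyl]oxy}methyl)-6-formyl-2,4-dihydroxybenzoate
Conditions: TFA–CH2Cl2 (1:4), H2O (5 equiv), 0 → 20 °C
Reagents that add atoms: water, O
Why: Acid hydrolysis of the two MOM acetals and the dimethyl acetal; once the C5′ formyl group para to the benzylic carbon is free, it and the C4′ ester disfavour benzylic ionization, so the fumarate ester and both allyl esters should survive dilute TFA at or below room temperature.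

Step 11
Reactants: 4 2,4-bis(allyloxy)-3-formyl-6-methylbenzoic acid; 17 allyl 3-({[(2E)-4-(allyloxy)-4-oxobut-2-enoyl]oxy}methyl)-6-formyl-2,4-dihydroxybenzoate
Product: 19 allyl-protected depside (the C1′ ester of 17 with acid 4), via mixed anhydride 18 (not isolated)
Conditions: 4, (CF3CO)2O, toluene, 0 °C; then 17, 20 °C; pH 7 phosphate wash
Reagents that add atoms: none
Why: Mixed trifluoroacetic anhydride esterification, the classical depside coupling; it activates the hindered acid as an acylium-like species in an acidic medium (no phenoxide, hence no quinone methide), and the C1′ hydroxyl should react because the C3′ hydroxyl is tied up in a hydrogen bond to the C4′ ester carbonyl.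

Step 12
Reactants: 19 allyl-protected depside
Product: 21 depside with free C5 hydroxyl and C6′ hydrogen (lactol as equilibrating pair), via formyl acid 20 (not isolated)
Conditions: Pd(PPh3)4 (5 mol %), PhNHMe, THF, 20 °C, argon; cold 0.5 M HCl wash
Reagents that add atoms: none
Why: Tsuji–Trost deallylation; zerovalent palladium ionizes the two allyl esters and the two allyl ethers of acidic ortho-carbonyl phenols, and N-methylaniline takes up the allyl groups while being too weakly basic to form phenoxides and too poor a nucleophile for the fumarate or the aldehydes at this temperature. The liberated ortho-formyl benzoic acid 20 should close spontaneously to the hydroxyphthalide.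

Step 13
Reactants: 21 depside with free C5 hydroxyl and C6′ hydrogen
Product: 22 depsidone (target constitution, lactol as equilibrating pair)
Conditions: depsidone-synthase cytochrome P450 with its NADPH–P450 reductase (yeast microsomes), NADPH (cat.), D-glucose, glucose dehydrogenase, air, KH2PO4/K2HPO4 buffer pH 7.4, 5% DMSO, 28 °C; then pH 2.5, EtOAc
Reagents that add atoms: none
Why: Proposed new method: the enzyme's iron-oxo haem radical cation (tetravalent iron) should take a hydrogen atom from the C3′ hydroxyl and then from the C5 hydroxyl; the ring B radical carries spin on C6′ (para to its oxygen), the C5 oxygen bonds to that carbon, and loss of the C6′ hydrogen restores the aromatic ring, while O2 ends as water at the expense of NADPH. The closest known reaction type is the cytochrome P450 oxidative phenol coupling that turns depsides into depsidones in lichen and fungal biosynthesis and has been reproduced with heterologously expressed enzymes on their native depsides; it has not been applied to a depside bearing a fumarate half-ester and an ortho-formyl carboxylate. Ring C closes in a seven-membered mode, formally 7-endo-trig at C6′ with the aromatic bond C6′–C1′ inside the new ring, helped by the C7 ester, which holds the C5 oxygen within bonding distance of C6′. No stereocenter is formed, and the lactol carbon stays an equilibrating pair. The step needs carbon–oxygen coupling at C6′ rather than carbon–carbon coupling or oxygen rebound: C6′ is the only unsubstituted carbon of ring B, the other spin-bearing carbons of both rings are substituted or cannot reach across the tether, and the active site of a β-orcinol depsidone synthase is built to place C6′ of such a depside under the C5 oxygen. At pH 7.4 the lactol is open as a C4′ carboxylate with a C5′ formyl group, which resembles the free C4′ carboxylate of the native depsides, and the mild aqueous medium spares the aldehyde, the fumarate and the benzylic ester that chemical one-electron oxidants would attack.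

Step 14
Reactants: 22 depsidone (lactol as equilibrating pair)
Product: 23 N,N-dimethyl-1-phenylethylammonium salt of the (R)-lactol depsidone
Conditions: PhCH(Me)NMe2 (1.0 equiv; enantiomer chosen for the lactol configuration of 23), MeCN–i-PrOAc, slurry 35 → 5 °C, seeding, filtration
Reagents that add atoms: N,N-dimethyl-1-phenylethylamine, CC(N(C)C)c1ccccc1
Why: Proposed new method: one equivalent of a tertiary amine deprotonates only the fumaric carboxylic acid, while in the mother liquor the lactol carbon epimerizes by ring opening to the ortho-formyl benzoic acid and reclosure, so the less soluble diastereomeric salt, that of the (R)-lactol by choice of the amine enantiomer, should grow at the expense of the other and the new stereocenter is set by the lattice of the salt; the closest known reaction type is crystallization-induced diastereomer transformation of epimerizable carboxylic acids as chiral ammonium salts, which has not been shown for a hydroxyphthalide lactol carbon.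

Step 15
Reactants: 23 ammonium salt of the (R)-lactol depsidone
Product: 24 target depsidone, (R)-lactol
Conditions: 0.5 M aq HCl, 0 °C, slurry; filtration; cold H2O wash; vacuum drying
Reagents that add atoms: none
Why: Liberation of a carboxylic acid from its ammonium salt by a stronger acid, run as a cold solid-to-solid slurry conversion; the free acid is expected to be insoluble in cold dilute HCl, so the lactol should never be in solution long enough to open and the (R) configuration set in step 14 should be carried into the solid.

## Compound list

1 | methyl orsellinate | COC(=O)c1c(C)cc(O)cc1O | starting material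
2 | methyl haematommate | COC(=O)c1c(C)cc(O)c(C=O)c1O | intermediate
3 | methyl 2,4-bis(allyloxy)-3-formyl-6-methylbenzoate | COC(=O)c1c(C)cc(OCC=C)c(C=O)c1OCC=C | intermediate
4 | 2,4-bis(allyloxy)-3-formyl-6-methylbenzoic acid | OC(=O)c1c(C)cc(OCC=C)c(C=O)c1OCC=C | intermediate
5 | maleic anhydride | O=C1OC(=O)C=C1 | starting material
6 | mono-allyl maleate (not isolated) | C=CCOC(=O)/C=C\C(=O)O | intermediate
7 | mono-allyl fumarate | C=CCOC(=O)/C=C/C(=O)O | intermediate
8 | 3,5-dihydroxybenzaldehyde | O=Cc1cc(O)cc(O)c1 | starting material
9 | 3,5-bis(methoxymethoxy)benzaldehyde | O=Cc1cc(OCOC)cc(OCOC)c1 | intermediate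
10 | 1-(dimethoxymethyl)-3,5-bis(methoxymethoxy)benzene | COC(OC)c1cc(OCOC)cc(OCOC)c1 | intermediate
11 | [4-(dimethoxymethyl)-2,6-bis(methoxymethoxy)phenyl]lithium (not isolated) | COC(OC)c1cc(OCOC)c([Li])c(OCOC)c1 | intermediate
12 | [4-(dimethoxymethyl)-2,6-bis(methoxymethoxy)phenyl]methanol | COC(OC)c1cc(OCOC)c(CO)c(OCOC)c1 | intermediate
13 | ring-lithiated lithium alkoxide of 12 (not isolated) | COC(OC)c1cc(OCOC)c(CO[Li])c(OCOC)c1[Li] | intermediate
14 | lithium 6-(dimethoxymethyl)-3-(hydroxymethyl)-2,4-bis(methoxymethoxy)benzoate (not isolated) | [Li]OC(=O)c1c(OCOC)c(CO)c(OCOC)cc1C(OC)OC | intermediate
15 | allyl 6-(dimethoxymethyl)-3-(hydroxymethyl)-2,4-bis(methoxymethoxy)benzoate | C=CCOC(=O)c1c(OCOC)c(CO)c(OCOC)cc1C(OC)OC | intermediate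
16 | allyl 3-({[(2E)-4-(allyloxy)-4-oxobut-2-enoyl]oxy}methyl)-6-(dimethoxymethyl)-2,4-bis(methoxymethoxy)benzoate | C=CCOC(=O)c1c(OCOC)c(COC(=O)/C=C/C(=O)OCC=C)c(OCOC)cc1C(OC)OC | intermediate
17 | allyl 3-({[(2E)-4-(allyloxy)-4-oxobut-2-enoyl]oxy}methyl)-6-formyl-2,4-dihydroxybenzoate | C=CCOC(=O)c1c(O)c(COC(=O)/C=C/C(=O)OCC=C)c(O)cc1C=O | intermediate
18 | 2,4-bis(allyloxy)-3-formyl-6-methylbenzoic trifluoroacetic anhydride (not isolated) | Cc1cc(OCC=C)c(C=O)c(OCC=C)c1C(=O)OC(=O)C(F)(F)F | intermediate
19 | allyl-protected depside (four allyl groups) | Cc1cc(OCC=C)c(C=O)c(OCC=C)c1C(=O)Oc1cc(C=O)c(C(=O)OCC=C)c(O)c1COC(=O)/C=C/C(=O)OCC=C | intermediate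
20 | ring-open formyl acid of the depside (not isolated) | Cc1cc(O)c(C=O)c(O)c1C(=O)Oc1cc(C=O)c(C(=O)O)c(O)c1COC(=O)/C=C/C(=O)O | intermediate
21 | depside, lactol as equilibrating pair | Cc1cc(O)c(C=O)c(O)c1C(=O)Oc1c(COC(=O)/C=C/C(=O)O)c(O)c2c(c1)C(O)OC2=O | intermediate
22 | depsidone, lactol as equilibrating pair | Cc1cc(O)c(C=O)c2c1C(=O)Oc1c(COC(=O)/C=C/C(=O)O)c(O)c3c(c1O2)C(O)OC3=O | intermediate
23 | N,N-dimethyl-1-phenylethylammonium salt of the (R)-lactol depsidone (the structures do not show the hand of the enantiopure amine) | Cc1cc(O)c(C=O)c2c1C(=O)Oc1c(COC(=O)/C=C/C(=O)[O-])c(O)c3c(c1O2)[C@H](O)OC3=O.CC([NH+](C)C)c1ccccc1 | intermediate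
24 | target depsidone, (R)-lactol | Cc1cc(O)c(C=O)c2c1C(=O)Oc1c(COC(=O)/C=C/C(=O)O)c(O)c3c(c1O2)[C@H](O)OC3=O | target

## Step count and weak points

Total: 15 steps. Longest linear sequence: 11 steps (steps 5 to 15, from 8).

**Step 13 (key step, proposed new method).** The most likely failure is the absence of productive binding, because the C2′ fumarate and the open formyl carboxylate are foreign to the enzyme. Turnover would then be missing or diverted to oxygen rebound (hydroxylation at C6′ or at the C1 methyl), while slow hydrolysis of the benzylic ester in buffer erodes the substrate. The fallback uses known chemistry, a copper-mediated ether closure of a halogenated depside. Compound 2 is allylated only at the hydroxyl para to the ester (allyl bromide, 1 equiv K2CO3, acetone) to methyl 4-(allyloxy)-3-formyl-2-hydroxy-6-methylbenzoate F1. Saponification (KOH, aqueous DMSO) gives 4-(allyloxy)-3-formyl-2-hydroxy-6-methylbenzoic acid F2, in which the future C5 hydroxyl is free. Phenol 17 is iodinated at C6′, its only free ring position (N-iodosuccinimide, MeCN), to allyl 3-({[(2E)-4-(allyloxy)-4-oxobut-2-enoyl]oxy}methyl)-6-formyl-2,4-dihydroxy-5-iodobenzoate F3. The trifluoroacetic anhydride coupling of step 11 joins F2 and F3 to the iodo depside F4. CuI with N,N-dimethylglycine and 1 equiv Cs2CO3 (MeCN, 60 °C) closes ring C by intramolecular Ullmann etherification, the iodide being activated by the ortho formyl group, to the tris-allyl depsidone F5. Deallylation as in step 12 completes the return. The fallback sets out from 2 and 17 and rejoins the route at 22.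

**Step 14 (proposed new method).** The salt may crystallize as a solid solution of both lactol configurations, the amine may pull material into the ring-open carboxylate, or epimerization in the slurry may be too slow. The fallback uses known chemistry: enantiomer separation of 22 by preparative supercritical-fluid chromatography on an immobilized amylose tris(3,5-dimethylphenylcarbamate) phase (CO2–MeCN with 0.1% formic acid, no alcohol, column below 10 °C). The (R)-enantiomer is collected into a cold receiver and precipitated at once. It sets out from 22 and rejoins at 24, makes no new compound and makes step 15 unnecessary.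

**Step 11.** Slow acylation of the electron-poor, ortho-substituted C1′ phenol by a di-ortho-substituted acyl donor may let trifluoroacetylation and acid-promoted loss of the benzylic fumarate compete. The fallback changes the acyl donor and the medium. Acid 4 is converted with oxalyl chloride and catalytic DMF to 2,4-bis(allyloxy)-3-formyl-6-methylbenzoyl chloride F6, which acylates 17 in CH2Cl2 with pyridine at 0 °C; pyridine is too weak a base to form the phenoxide. It sets out from 4 and rejoins at 19.

**Step 10.** The methoxymethyl cation or formaldehyde released may alkylate the activated C6′ position. Prolonged acid may also solvolyse the benzylic ester, or hydrolyse the C4′ allyl ester with help from the hydrate of the neighbouring formyl group. The fallback changes the order so that no fumarate is present in the acid step. Compound 15 is deprotected (2 M HCl, THF) to allyl 6-formyl-2,4-dihydroxy-3-(hydroxymethyl)benzoate F7. Its primary alcohol alone is then esterified with 7 by a Mitsunobu reaction (PPh3, diisopropyl azodicarboxylate, THF, 0 °C); the phenols are not activated and the carboxylic acid out-competes them as nucleophile. It sets out from 15 and rejoins at 17.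

**Step 8.** The second lithiation of the alkoxide may be incomplete or misdirected (aggregation of the dianion, attack at the acetal), and cyclization onto the acetal may occur if the carboxylic acid is set free. The fallback replaces deprotonation by halogen–metal exchange on a protected alcohol. Compound 12 is silylated (TBSCl, imidazole, DMF) to tert-butyl{[4-(dimethoxymethyl)-2,6-bis(methoxymethoxy)benzyl]oxy}dimethylsilane F8. Bromination at one of its two equivalent ring positions (N-bromosuccinimide, MeCN, 0 °C) gives the aryl bromide F9. Exchange with n-BuLi (THF, −78 °C) and quench with allyl chloroformate gives allyl 3-({[tert-butyl(dimethyl)silyl]oxy}methyl)-6-(dimethoxymethyl)-2,4-bis(methoxymethoxy)benzoate F10, which is desilylated (Bu4NF, AcOH, THF). It sets out from 12 and rejoins at 15.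

## Further compounds

F1 | step 13 | methyl 4-(allyloxy)-3-formyl-2-hydroxy-6-methylbenzoate | COC(=O)c1c(C)cc(OCC=C)c(C=O)c1O
F2 | step 13 | 4-(allyloxy)-3-formyl-2-hydroxy-6-methylbenzoic acid | OC(=O)c1c(C)cc(OCC=C)c(C=O)c1O
F3 | step 13 | allyl 3-({[(2E)-4-(allyloxy)-4-oxobut-2-enoyl]oxy}methyl)-6-formyl-2,4-dihydroxy-5-iodobenzoate | C=CCOC(=O)c1c(O)c(COC(=O)/C=C/C(=O)OCC=C)c(O)c(I)c1C=O
F4 | step 13 | iodo depside (C1′ ester of F3 with acid F2) | Cc1cc(OCC=C)c(C=O)c(O)c1C(=O)Oc1c(I)c(C=O)c(C(=O)OCC=C)c(O)c1COC(=O)/C=C/C(=O)OCC=C
F5 | step 13 | tris-allyl depsidone (C3 allyl ether, C4′ allyl ester, allyl fumarate, C5′ formyl) | Cc1cc(OCC=C)c(C=O)c2c1C(=O)Oc1c(COC(=O)/C=C/C(=O)OCC=C)c(O)c(C(=O)OCC=C)c(C=O)c1O2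
F0 | step 14 | none | none
F6 | step 11 | 2,4-bis(allyloxy)-3-formyl-6-methylbenzoyl chloride | Cc1cc(OCC=C)c(C=O)c(OCC=C)c1C(=O)Cl
F7 | step 10 | allyl 6-formyl-2,4-dihydroxy-3-(hydroxymethyl)benzoate | C=CCOC(=O)c1c(O)c(CO)c(O)cc1C=O
F8 | step 8 | tert-butyl{[4-(dimethoxymethyl)-2,6-bis(methoxymethoxy)benzyl]oxy}dimethylsilane | COC(OC)c1cc(OCOC)c(CO[Si](C)(C)C(C)(C)C)c(OCOC)c1
F9 | step 8 | {[3-bromo-4-(dimethoxymethyl)-2,6-bis(methoxymethoxy)benzyl]oxy}(tert-butyl)dimethylsilane | COC(OC)c1cc(OCOC)c(CO[Si](C)(C)C(C)(C)C)c(OCOC)c1Br
F10 | step 8 | allyl 3-({[tert-butyl(dimethyl)silyl]oxy}methyl)-6-(dimethoxymethyl)-2,4-bis(methoxymethoxy)benzoate | C=CCOC(=O)c1c(OCOC)c(CO[Si](C)(C)C(C)(C)C)c(OCOC)cc1C(OC)OC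
A1 | alternative 1 | diisopropyl squarate | CC(C)OC1=C(OC(C)C)C(=O)C1=O
A2 | alternative 1 | tert-butyl 3-{1-hydroxy-2-isopropoxy-3-[(methoxymethoxy)methyl]-4-oxocyclobut-2-en-1-yl}-4,4-diethoxybut-2-enoate (racemic, alkene geometry immaterial) | O=C1C(COCOC)=C(OC(C)C)C1(O)C(=CC(=O)OC(C)(C)C)C(OCC)OCC
A3 | alternative 1 | ring B hydroquinone with C1′ isopropyl ether, C4′ tert-butyl ester and C5′ diethyl acetal | Oc1c(COCOC)c(OC(C)C)c(O)c(C(OCC)OCC)c1C(=O)OC(C)(C)C
A4 | alternative 2 | ring B aryl 2-diazo-4-methyl-3-oxopent-4-enoate with a (3,3-dimethoxyprop-1-yn-1-yl)oxy group on C6′ | C=C(C)C(=O)C(=[N+]=[N-])C(=O)Oc1c(CO[Si](C)(C)C(C)(C)C)c(OCOC)c(C(=O)OC(C)(C)C)c(C(OC)OC)c1OC#CC(OC)OC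
A5 | alternative 2 | protected depsidone with free C3 phenol and C4 dimethyl acetal | Cc1cc(O)c(C(OC)OC)c2c1C(=O)Oc1c(CO[Si](C)(C)C(C)(C)C)c(OCOC)c(C(=O)OC(C)(C)C)c(C(OC)OC)c1O2
A6 | alternative 3 | 6-(2,4-dioxopentyl)-2,2-dimethyl-4H-1,3-dioxin-4-one | CC(=O)CC(=O)CC1=CC(=O)OC(C)(C)O1
A7 | alternative 3 | ring B fluorophenol (C6′ fluorine, C1′ hydroxyl free) | Oc1c(CO[Si](C)(C)C(C)(C)C)c(OCOC)c(C(=O)OC(C)(C)C)c(C(OC)OC)c1F
A8 | alternative 3 | depside, ring B aryl ester of orsellinic acid with C6′ fluorine | Cc1cc(O)cc(O)c1C(=O)Oc1c(CO[Si](C)(C)C(C)(C)C)c(OCOC)c(C(=O)OC(C)(C)C)c(C(OC)OC)c1F
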